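Ring C of the target hides a dimethylated acetonedicarboxylate. C17–C13(Me)–C14–C8(Me)–C7 is a 1,3-bis-nucleophile, and C9–C11–C12 is an enal. Everything rests on joining these two pieces through C8–C9 and C12–C13. One amine-catalysed Michael–aldol domino closes the cyclohexanone and sets C8, C9, C12 and C13, including both quaternary carbons, next to the lactate-derived C10. Its precursors are an epimerisable, constitutionally symmetric keto diester and an enantiopure γ-silyloxy enal. Afterwards C12 is deoxygenated and both esters are taken to aldehydes. C17 then receives the furan, a C17-tethered Darzens closure builds the glycidate at C14, and C7 is joined to a pyranone alkenyl iodide.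

Key step: step 5

Remark: limonoid atom numbers are used. β is the face of ring C that carries the C8 methyl group, and α is the opposite face. Stereocentres that a later step erases are drawn in the expected configuration or, where no preference is expected, left open.

Step 1
Reactants: 1 dimethyl 3-oxopentanedioate
Product: 2 dimethyl 2,4-dimethyl-3-oxopentanedioate (mixture of stereoisomers)
Conditions: MeI (2.1 equiv), K2CO3, acetone, reflux
Reagents that add atoms: iodomethane CI
Why: β-Keto ester alkylation: each doubly activated methylene is deprotonated by carbonate and methylated once, a second alkylation at the same carbon being slower for steric reasons, and the two new stereocentres stay an epimerisable mixture because both are re-formed in step 5.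

Step 2
Reactants: 3 methyl (R)-lactate
Product: 4 methyl (R)-2-(tert-butyldimethylsilyloxy)propanoate
Conditions: TBSCl, imidazole, DMF, rt
Reagents that add atoms: tert-butyldimethylsilyl chloride CC(C)(C)[Si](C)(C)Cl
Why: Imidazole-promoted silylation of a secondary alcohol forms only an O–Si bond and leaves the lactate stereocentre (later C10) untouched.

Step 3
Reactants: 4 methyl (R)-2-(tert-butyldimethylsilyloxy)propanoate
Product: 5 (R)-2-(tert-butyldimethylsilyloxy)propanal
Conditions: i-Bu2AlH, CH2Cl2, −78 °C; aqueous work-up
Reagents that add atoms: none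
Why: Partial ester reduction with i-Bu2AlH: the aluminium hemiacetal is stable at low temperature, so the configurationally labile α-silyloxy aldehyde appears only on work-up.

Step 4
Reactants: 5 (R)-2-(tert-butyldimethylsilyloxy)propanal
Product: 6 (R,E)-4-(tert-butyldimethylsilyloxy)pent-2-enal
Conditions: Ph3P=CHCHO, toluene, 80 °C
Reagents that add atoms: (triphenylphosphoranylidene)acetaldehyde O=CC=P(c1ccccc1)(c1ccccc1)c1ccccc1
Why: Wittig olefination with a formyl-stabilised ylide is E-selective and neutral, so the α-stereocentre is not epimerised.

Step 5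
Reactants: 2 dimethyl 2,4-dimethyl-3-oxopentanedioate; 6 (R,E)-4-(tert-butyldimethylsilyloxy)pent-2-enal
Product: 8 hydroxy cyclohexanone diester, via Michael adduct 7 (not isolated)
Conditions: (R)-α,α-diphenylprolinol trimethylsilyl ether (20 mol %), PhCO2H (20 mol %), toluene, 0 °C → rt; then Et3N (20 mol %), rt
Reagents that add atoms: none
Why: Proposed new method: the amine turns enal 6 into an E-configured iminium ion, the hydrogen-bonded enol of 2 adds through C8 to C9, hydrolysis frees aldehyde 7, and the second acidic carbon C13 then adds to C12 in a 6-(enolendo)-exo-trig aldol that closes ring C; the closest known reaction type is the diarylprolinol-silyl-ether-catalysed Michael–aldol domino of β-keto esters with enals, which has not been shown for an acyclic α,α'-dialkylated keto diester that must form two quaternary carbons. C9 is set by the catalyst, because the R-configured amine shields the unwanted enal face, and the open face is also the Felkin–Anh face of the C10 stereocentre (C–O bond anti to the incoming carbon), so catalyst and substrate are matched. C8 is set kinetically in the staggered open transition state, where the keto-ester arm C14 lies anti to C10 and the methyl group, the smallest substituent of the flat enol, takes the crowded sector between C10 and C11, which leaves C7 trans to C10. C13 and C12 are set under thermodynamic control because the aldol is reversible: with the C8 methyl group axial, the chair with an axial C13 ester avoids a 1,3-diaxial methyl/methyl contact, and the C12 hydroxyl group settles equatorial and hydrogen-bonded to that ester. The step needs 1,4- before 1,2-addition, which iminium activation secures, and it needs no regiochemical choice in the donor, which its constitutional symmetry secures, both stereoisomers of 2 converging through the enol. The weakly acidic medium keeps dienamine formation, and with it loss of configuration at C10, slow.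

Step 6
Reactants: 8 hydroxy cyclohexanone diester
Product: 9 C12 O-phenyl thionocarbonate
Conditions: PhOC(S)Cl, DMAP, MeCN, rt
Reagents that add atoms: O-phenyl chlorothionoformate ClC(=S)Oc1ccccc1
Why: Nucleophile-catalysed acylation of C12–OH (first half of the Barton–McCombie deoxygenation) avoids the metal alkoxide that xanthate formation would need and that would open the β-hydroxy ketone by retro-aldol cleavage.

Step 7
Reactants: 9 C12 O-phenyl thionocarbonate
Product: 10 keto diester (12-deoxy)
Conditions: Bu3SnH (0.5 M), AIBN (cat.), toluene, 90 °C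
Reagents that add atoms: none
Why: Barton–McCombie deoxygenation: the stannyl radical adds to C=S, the C12–O bond fragments, and the secondary radical is trapped by concentrated Bu3SnH before a 1,2-acyl shift towards C13 can compete, so only the C12 stereocentre disappears.

Step 8
Reactants: 10 keto diester (12-deoxy)
Product: 11 triol
Conditions: LiAlH4, THF, 0 °C
Reagents that add atoms: none
Why: Exhaustive hydride reduction removes the need to tell a hindered ketone from two neopentyl esters; hydride should reach C14 from the α face, away from the two axial α-substituents, but step 9 erases this centre.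

Step 9
Reactants: 11 triol
Product: 12 keto dialdehyde
Conditions: Dess–Martin periodinane (excess), CH2Cl2, rt
Reagents that add atoms: none
Why: Dess–Martin oxidation converts hindered alcohols under near-neutral conditions, so the non-enolisable β-keto aldehyde units never meet a base that could cause deformylation or retro-aldol cleavage.

Step 10
Reactants: 12 keto dialdehyde; 13 3-bromofuran
Product: 16 C17 furyl carbinol, via 3-furyllithium 14 (not isolated), via furyltitanium triisopropoxide 15 (not isolated)
Conditions: 13, n-BuLi, THF, −78 °C; ClTi(OiPr)3, −78 °C; then 12, −78 → −30 °C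
Reagents that add atoms: none
Why: Bromine–lithium exchange, transmetalation and carbonyl addition of an aryltitanium triisopropoxide, a bulky and weakly basic reagent that adds to aldehydes but not to ketones and that should pick the C17 formyl group (flanked by CH2-12) over the C7 formyl group (screened by C9 and its branched silyloxyethyl chain); the C17 formyl group keeps its hydrogen under the ring and is attacked on its outer face, anti to C14 (Felkin–Anh), which gives the carbinol drawn, a centre that steers step 12 and is erased in step 14.

Step 11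
Reactants: 16 C17 furyl carbinol
Product: 17 C17 chloroacetate
Conditions: (ClCH2CO)2O, DMAP (cat.), pyridine, CH2Cl2, 0 °C
Reagents that add atoms: chloroacetic anhydride O=C(CCl)OC(=O)CCl
Why: DMAP-catalysed esterification with the anhydride acylates the only hydroxyl group and leaves aldehyde, ketone, furan and silyl ether untouched.

Step 12
Reactants: 17 C17 chloroacetate
Product: 19 14,15-epoxy δ-lactone aldehyde, via chlorohydrin alkoxide 18 (not isolated)
Conditions: KOt-Bu (1.05 equiv), THF (high dilution), −78 → −30 °C
Reagents that add atoms: none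
Why: Intramolecular Darzens condensation: the six-membered tether makes the ketone between two quaternary carbons reachable and forces C16 cis to C13 on the oxirane, which fixes C15, while C14 is fixed because ring C, not tied by any C7–O–C10 bridge, can flip to put the bulky C17 equatorial, so the enolate bonds trans-diequatorially (chair-like lactone, equatorial furan) on the face away from the now axial C10 chain and the resulting axial alkoxide, anti to C–Cl, closes the β-epoxide; attack on the C7 formyl group would need an eight-membered ring.

Step 13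
Reactants: 19 14,15-epoxy δ-lactone aldehyde
Product: 20 hydroxy glycidic methyl ester
Conditions: MeOH, Et3N, DMAP (cat.), 0 °C → rt
Reagents that add atoms: methanol CO
Why: Lactone methanolysis (transesterification under amine catalysis): the α-oxygenated, trans-fused δ-lactone is the only activated acyl group, ring opening lets ring C relax, and the absence of alkoxide base keeps the hemiacetal of the C7 aldehyde from fragmenting towards the oxirane.

Step 14
Reactants: 20 hydroxy glycidic methyl ester
Product: 21 furyl ketone aldehyde
Conditions: Dess–Martin periodinane, CH2Cl2, 0 °C → rt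
Reagents that add atoms: none
Why: Dess–Martin oxidation of the furyl carbinol under near-neutral conditions blocks relactonisation, removes the auxiliary C17 centre and leaves aldehyde, oxirane and furan intact.

Step 15
Reactants: 22 2-methylbut-3-yn-2-ol
Product: 23 (Z)-2-methyl-3-(tributylstannyl)-4-(trimethylsilyl)but-3-en-2-ol
Conditions: Bu3SnSiMe3, Pd(PPh3)4 (cat.), THF, 65 °C
Reagents that add atoms: tributyl(trimethylsilyl)stannane CCCC[Sn](CCCC)(CCCC)[Si](C)(C)C
Why: Palladium-catalysed silylstannation of a terminal alkyne is a syn addition that puts tin on the internal and silicon on the terminal carbon, which fixes the later C5=C6 geometry.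

Step 16
Reactants: 23 (Z)-2-methyl-3-(tributylstannyl)-4-(trimethylsilyl)but-3-en-2-ol; 24 ethyl (Z)-3-iodoacrylate
Product: 26 (E)-6,6-dimethyl-5-[(trimethylsilyl)methylidene]-5,6-dihydro-2H-pyran-2-one, via hydroxy dienoate 25 (not isolated)
Conditions: Pd2(dba)3 (cat.), AsPh3, CuI (cat.), DMF, 45 °C; then PPTS (cat.), toluene, 80 °C
Reagents that add atoms: none
Why: Stille coupling with retention at both alkenyl carbons, helped by copper co-catalysis at the hindered stannane; the Z-enoate holds the ester next to the tertiary alcohol, so acid-catalysed lactonisation closes the pyranone.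

Step 17
Reactants: 26 (E)-6,6-dimethyl-5-[(trimethylsilyl)methylidene]-5,6-dihydro-2H-pyran-2-one
Product: 27 (E)-5-(iodomethylidene)-6,6-dimethyl-5,6-dihydro-2H-pyran-2-one
Conditions: NIS, (CF3)2CHOH, 0 °C, dark
Reagents that add atoms: N-iodosuccinimide O=C1CCC(=O)N1I
Why: Electrophilic iododesilylation (ipso substitution through a β-silyl cation) in a polar, non-nucleophilic solvent proceeds with retention, so iodine stays trans to the CMe2 carbon.

Step 18
Reactants: 21 furyl ketone aldehyde; 27 (E)-5-(iodomethylidene)-6,6-dimethyl-5,6-dihydro-2H-pyran-2-one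
Product: 29 C7 dienyl carbinol, via alkenylchromium dichloride 28 (not isolated)
Conditions: CrCl2 (excess), NiCl2 (cat.), DMSO, rt
Reagents that add atoms: none
Why: Nozaki–Hiyama–Kishi coupling: zerovalent nickel inserts into the C–I bond with retention, transmetalation gives the alkenylchromium species, and this adds to aldehydes only, so furyl ketone, esters, lactone and oxirane are spectators; the C7 carbinol forms as a mixture that step 19 erases.

Step 19
Reactants: 29 C7 dienyl carbinol
Product: 30 O-silyl ether of the target
Conditions: Dess–Martin periodinane, CH2Cl2, 0 °C → rt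
Reagents that add atoms: none
Why: Dess–Martin oxidation of the allylic alcohol gives the cross-conjugated dienone without acid or base, so the E geometry (acyl group trans to CMe2, also the less strained isomer) is kept.

Step 20
Reactants: 30 O-silyl ether of the target
Product: 31 target CNP0293135.1
Conditions: HF·pyridine, pyridine, THF, 0 °C → rt
Reagents that add atoms: none
Why: Fluoride-induced silyl ether cleavage with pyridine-buffered HF is mild enough for oxirane, dienone and lactone, and C10 keeps the configuration brought in by the lactate.

Compound list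
1 | dimethyl 3-oxopentanedioate | COC(=O)CC(=O)CC(=O)OC | starting material
2 | dimethyl 2,4-dimethyl-3-oxopentanedioate, stereoisomer mixture | COC(=O)C(C)C(=O)C(C)C(=O)OC | intermediate
3 | methyl (R)-lactate | C[C@@H](O)C(=O)OC | starting material
4 | methyl (R)-2-(tert-butyldimethylsilyloxy)propanoate | C[C@@H](O[Si](C)(C)C(C)(C)C)C(=O)OC | intermediate
5 | (R)-2-(tert-butyldimethylsilyloxy)propanal | C[C@@H](O[Si](C)(C)C(C)(C)C)C=O | intermediate
6 | (R,E)-4-(tert-butyldimethylsilyloxy)pent-2-enal | O=C/C=C/[C@@H](C)O[Si](C)(C)C(C)(C)C | intermediate
7 | open-chain Michael adduct aldehyde, C8 and C9 as in 8, C13 epimeric | O=CC[C@H]([C@@H](C)O[Si](C)(C)C(C)(C)C)[C@@](C)(C(=O)OC)C(=O)C(C)C(=O)OC | intermediate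
8 | dimethyl 4-[(1R)-1-(TBSO)ethyl]-6-hydroxy-1,3-dimethyl-2-oxocyclohexane-1,3-dicarboxylate; C8 Me β, C9 H α, C13 Me α, C12 OH β | O=C1[C@](C)(C(=O)OC)[C@H](O)C[C@H]([C@@H](C)O[Si](C)(C)C(C)(C)C)[C@@]1(C)C(=O)OC | intermediate
9 | C12 O-phenyl thionocarbonate of 8 | O=C1[C@](C)(C(=O)OC)[C@H](OC(=S)Oc2ccccc2)C[C@H]([C@@H](C)O[Si](C)(C)C(C)(C)C)[C@@]1(C)C(=O)OC | intermediate
10 | dimethyl 4-[(1R)-1-(TBSO)ethyl]-1,3-dimethyl-2-oxocyclohexane-1,3-dicarboxylate; C8 Me β, C9 H α, C13 Me α | O=C1[C@](C)(C(=O)OC)CC[C@H]([C@@H](C)O[Si](C)(C)C(C)(C)C)[C@@]1(C)C(=O)OC | intermediate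
11 | 2,6-bis(hydroxymethyl)-2,6-dimethyl-3-[(1R)-1-(TBSO)ethyl]cyclohexan-1-ol, C14 OH drawn β | O[C@@H]1[C@](C)(CO)CC[C@H]([C@@H](C)O[Si](C)(C)C(C)(C)C)[C@@]1(C)CO | intermediate
12 | 4-[(1R)-1-(TBSO)ethyl]-1,3-dimethyl-2-oxocyclohexane-1,3-dicarbaldehyde | O=C1[C@](C)(C=O)CC[C@H]([C@@H](C)O[Si](C)(C)C(C)(C)C)[C@@]1(C)C=O | intermediate
13 | 3-bromofuran | Brc1ccoc1 | starting material
14 | 3-furyllithium | [Li]c1ccoc1 | intermediate
15 | (furan-3-yl)titanium triisopropoxide | CC(C)O[Ti](OC(C)C)(OC(C)C)c1ccoc1 | intermediate
16 | keto aldehyde with furan-3-yl(hydroxy)methyl group at C13, C17 as in D-ring limonoids | O=C1[C@](C)([C@@H](O)c2ccoc2)CC[C@H]([C@@H](C)O[Si](C)(C)C(C)(C)C)[C@@]1(C)C=O | intermediate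
17 | chloroacetate of 16 | O=C1[C@](C)([C@@H](OC(=O)CCl)c2ccoc2)CC[C@H]([C@@H](C)O[Si](C)(C)C(C)(C)C)[C@@]1(C)C=O | intermediate
18 | potassium alkoxide of the 15-chloro-14-hydroxy δ-lactone, O14 β, Cl anti to O14 | O=C3[C@H](Cl)[C@@]2([O-])[C@](C)([C@@H](O3)c1ccoc1)CC[C@H]([C@@H](C)O[Si](C)(C)C(C)(C)C)[C@@]2(C)C=O.[K+] | intermediate
19 | 14β,15β-epoxy δ-lactone (C16–O–C17) with C7 formyl group and C10 OTBS | O=C3[C@H]1O[C@@]12[C@](C)([C@@H](O3)c1ccoc1)CC[C@H]([C@@H](C)O[Si](C)(C)C(C)(C)C)[C@@]2(C)C=O | intermediate
20 | methyl glycidate with free C17 furyl carbinol and C7 formyl group | COC(=O)[C@H]1O[C@@]12[C@](C)([C@@H](O)c1ccoc1)CC[C@H]([C@@H](C)O[Si](C)(C)C(C)(C)C)[C@@]2(C)C=O | intermediate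
21 | methyl glycidate with C17 3-furoyl group and C7 formyl group | COC(=O)[C@H]1O[C@@]12[C@](C)(C(=O)c1ccoc1)CC[C@H]([C@@H](C)O[Si](C)(C)C(C)(C)C)[C@@]2(C)C=O | intermediate
22 | 2-methylbut-3-yn-2-ol | CC(C)(O)C#C | starting material
23 | (Z)-2-methyl-3-(tributylstannyl)-4-(trimethylsilyl)but-3-en-2-ol | CC(C)(O)/C(=C/[Si](C)(C)C)[Sn](CCCC)(CCCC)CCCC | intermediate
24 | ethyl (Z)-3-iodoacrylate | CCOC(=O)/C=C\I | starting material
25 | ethyl (2Z)-4-(2-hydroxypropan-2-yl)-5-(trimethylsilyl)penta-2,4-dienoate, silicon cis to the enoate arm | CCOC(=O)/C=C\C(=C/[Si](C)(C)C)C(C)(C)O | intermediate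
26 | (E)-6,6-dimethyl-5-[(trimethylsilyl)methylidene]-5,6-dihydro-2H-pyran-2-one | C[Si](C)(C)/C=C1\C=CC(=O)OC1(C)C | intermediate
27 | (E)-5-(iodomethylidene)-6,6-dimethyl-5,6-dihydro-2H-pyran-2-one | I/C=C1\C=CC(=O)OC1(C)C | intermediate
28 | alkenylchromium dichloride derived from 27 | Cl[Cr](Cl)/C=C1\C=CC(=O)OC1(C)C | intermediate
29 | C7 carbinol (both epimers) carrying the pyranone ylidene unit | COC(=O)[C@H]1O[C@@]12[C@](C)(C(=O)c1ccoc1)CC[C@H]([C@@H](C)O[Si](C)(C)C(C)(C)C)[C@@]2(C)C(O)/C=C1\C=CC(=O)OC1(C)C | intermediate
30 | C10 O-TBS ether of the target | COC(=O)[C@H]1O[C@@]12[C@](C)(C(=O)c1ccoc1)CC[C@H]([C@@H](C)O[Si](C)(C)C(C)(C)C)[C@@]2(C)C(=O)/C=C1\C=CC(=O)OC1(C)C | intermediate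
31 | CNP0293135.1 | COC(=O)[C@H]1O[C@@]12[C@](C)(C(=O)c1ccoc1)CC[C@H]([C@@H](C)O)[C@@]2(C)C(=O)/C=C1\C=CC(=O)OC1(C)C | target

Total step count: 20. Longest linear sequence: 16 steps (steps 2–14 and 18–20, from methyl (R)-lactate).

Steps most likely to fail

Step 5. The fully substituted donor carbon may add too slowly, so that self-condensation of the enal or dienamine-mediated loss of configuration at C10 takes over. Face selection at the donor carbon C8 may also be poor. The fallback sets out from 2 and 6 and comes back at 8. Activation is moved from the acceptor to the donor. A 6'-hydroxy cinchona alkaloid, acting as base and hydrogen-bond donor, is a known way to add α-substituted β-keto esters to β-substituted enals with formation of adjacent quaternary and tertiary centres. Adduct 7 is then isolated, freed from its C8 epimer, and closed in a separate, known aldol step with piperidinium acetate in toluene under equilibrating conditions. No compound outside the list is made (F0).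

Step 12. Facial selectivity at C14 may be poor if the ring-flipped conformer is not the reacting one. The enolate may attack the C7 formyl group. The alkoxide base may cleave the chloroacetate, followed by retro-aldol loss of the furyl unit. The fallback sets out from 16 and comes back at 19, and it separates C–C bond formation from oxygen delivery.
- Carbinol 16 is esterified with diethylphosphonoacetic acid (DCC, DMAP) to the C17 phosphonoacetate F1.
- An intramolecular Horner–Wadsworth–Emmons reaction (LiCl, DBU, MeCN), which is blind to the ketone faces, gives the 14,15-unsaturated δ-lactone F2 with C16 necessarily cis to C13.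
- A Weitz–Scheffer-type epoxidation with t-BuOOLi in THF delivers the oxygen. Its stereochemical course is decided by the approach to the rigid bicyclic enoate and no longer by the conformation of an open keto ester.

Step 18. Addition to the very hindered aldehyde may be slow, excess divalent chromium may reduce the glycidic ester, or the chromium alkoxide may fragment towards the oxirane. The fallback sets out from 21 and comes back at 30, and it builds the side chain on the aldehyde from 22 and 24 without chromium.
- Zn(OTf)2/Et3N-mediated alkynylation with 22 gives the propargylic diol F3.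
- Dess–Martin oxidation gives the ynone F4.
- Hydroxyl-directed trans-hydrostannation ([Cp*RuCl]4, Bu3SnH) puts tin on C5, cis to the C7 acyl group, in the β-stannyl enone F5.
- Stille coupling with 24 gives the hydroxy trienoate F6, which lactonises under PPTS catalysis to 30.

Further compounds
F0 | step 5 | none | none
F1 | step 12 | C17 diethylphosphonoacetate of 16 | O=C1[C@](C)([C@@H](OC(=O)CP(=O)(OCC)OCC)c2ccoc2)CC[C@H]([C@@H](C)O[Si](C)(C)C(C)(C)C)[C@@]1(C)C=O
F2 | step 12 | 14,15-unsaturated δ-lactone aldehyde | O=C3C=C2[C@](C)([C@@H](O3)c1ccoc1)CC[C@H]([C@@H](C)O[Si](C)(C)C(C)(C)C)[C@@]2(C)C=O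
F3 | step 18 | C7 propargylic diol (C7 epimers) | COC(=O)[C@H]1O[C@@]12[C@](C)(C(=O)c1ccoc1)CC[C@H]([C@@H](C)O[Si](C)(C)C(C)(C)C)[C@@]2(C)C(O)C#CC(C)(C)O
F4 | step 18 | C7 ynone with tertiary alcohol | COC(=O)[C@H]1O[C@@]12[C@](C)(C(=O)c1ccoc1)CC[C@H]([C@@H](C)O[Si](C)(C)C(C)(C)C)[C@@]2(C)C(=O)C#CC(C)(C)O
F5 | step 18 | β-stannyl enone, tin cis to the C7 acyl group | COC(=O)[C@H]1O[C@@]12[C@](C)(C(=O)c1ccoc1)CC[C@H]([C@@H](C)O[Si](C)(C)C(C)(C)C)[C@@]2(C)C(=O)/C=C(\[Sn](CCCC)(CCCC)CCCC)C(C)(C)O
F6 | step 18 | hydroxy trienoate before lactonisation | COC(=O)[C@H]1O[C@@]12[C@](C)(C(=O)c1ccoc1)CC[C@H]([C@@H](C)O[Si](C)(C)C(C)(C)C)[C@@]2(C)C(=O)/C=C(\C=C/C(=O)OCC)C(C)(C)O
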